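The oak and alder runs are the two flasks I have, and oak still holds 33.6% of its substrate at its last reading, so I read from it how the yield changes while a flask runs.

| flask | substrate | partner | free catalyst | remark | time |
|---|---|---|---|---|---|
| oak | 0.34 mM | 1.2 equiv | 3.6 mol% | run made earlier |  |
| alder | 4.4 mM | 1.2 equiv | 3.6 mol% | run made earlier |  |
| grey | 0.25 mM | 1.20 equiv | 3.6 mol% |  | 4.0 min |
| green | 2.0 mM | 1.20 equiv | 3.6 mol% |  | 4.0 min |
| violet | 3.0 mM | 1.20 equiv | 3.6 mol% |  | 4.0 min |
| red | 0.30 mM | 1.20 equiv | 3.6 mol% |  | 4.0 min |
| blue | 1.0 mM | 1.20 equiv | 3.6 mol% |  | 4.0 min |

| run | time / s | product / % | substrate / % |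
|---|---|---|---|
| oak | 15.0 | 6.1 | 84.6 |
| oak | 40.0 | 13.5 | 67.8 |
| oak | 80.0 | 26.0 | 44.3 |
| oak | 120 | 33.3 | 33.6 |
| alder | 30.0 | 45.8 | 6.5 |
| alder | 60.0 | 54.4 | 0 |
| alder | 90.0 | 56.1 | 0.2 |
| alder | 120 | 56.2 | 1.4 |

(standard deviation of a reading: 1 percentage point)

- a reading or a percentage of product counts all its forms, free or not

- the flasks put in order of amount of product, in percent of the substrate charged, best first, at 4.0 min (grey / green / violet / red / blue)
- the same order at 25 s (grey / green / violet / red / blue)
- the amount of product, in percent of the substrate charged of the flask you put first, at 4.0 min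
- the amount of product, in percent of the substrate charged of the flask you put last, at 4.0 min

Between 80.0 s and 120 s the oak run gains 7.3 percentage points of product and loses 11 points of substrate. So the selectivity s, the share of lost substrate that becomes product, reads 0.682 in that slice, with the scatter of the readings on it. I use the last slice, where the lag of product has had longest to pass.

I suppose that the useful route runs with catalyst times substrate and an unseen loss with substrate squared. Then s = g/(g + x), where x is the fraction of the charge still there and g goes with the catalyst loading. The slice sat at x = 39.0%, so g = 83.6%. I call g the level point: the fraction of the charge left at which both routes take equal shares.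

Adding up the slices, product from the full charge down to x is g·ln((1 + g)/(g + x)). Run to the end, that gives 65.8%. Alder reads 56.2% at 120 s, so my supposition weakens at high charge. But blue at 1.0 mM stands nearer oak than alder in charge, so I put the top near my figure.

The forecast gives blue > green > violet > red > grey at 4.0 min and violet > green > blue > red > grey at 25 s, with top 57% (52% to 64%) and low 42% (36% to 48%): “Oak's incremental selectivity is rising and points to a similar final yield”. My top stands higher than the upper end of its range.

The flasks give blue > green > violet > red > grey at 4.0 min and violet > green > blue > red > grey at 25 s, with 64.6% in blue and 39.7% in grey. Both orders stand as forecast and low lies inside its range, but top lies above it.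

    substrate + free catalyst ⇌ catalyst intermediate A (K = 1800 M⁻¹, k = 954 M⁻¹ s⁻¹)
    partner + catalyst intermediate A → catalyst intermediate B (k = 1850 M⁻¹ s⁻¹)
    catalyst intermediate B → catalyst intermediate C (k = 0.934 s⁻¹)
    catalyst intermediate C → free catalyst + product (k = 5.05 s⁻¹)
    crystals ⇌ product, rate k5*(cs5 - [product]) while solid is left; crystals form when [product] > cs5 (solubility = 0.0790 mM, k = 3.23 s⁻¹)
    2 substrate → homo dimer (k = 9.59 M⁻¹ s⁻¹)

Blue lies 1.2 points from my 65.8%. The step making homo dimer from substrate is the main reason blue stands at 64.6%: the run without it gives 96.9%, and that step accounts for 91% of what is missing from a full yield. Now take grey with 0.9 mol% of free catalyst, which still has 40% of its substrate unbound at 4.0 min. Scaling the level point with loading gives 20.9%, and the sum down to that x gives 14.3% of product. That flask gives 12.7%.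

The data were computed with constants of no real substance, and the scatter is random.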